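The synthesis rests on cutting the pyranone ring C at C3–C4 and O1–C2. The feature exploited is that the acyl carbon C4 and the ether oxygen O1 sit on adjacent ring A carbons (C4a, C8a), as formyl and hydroxyl groups do in a salicylaldehyde. The C2=C3 unit, arylated at C2 and oxygenated at C3, maps onto the triple bond of an aryl silyl ynol ether. One rhodium-catalysed oxidative aldehyde C–H/O–H annulation should form both bonds, close ring C and install O3 as the only silyl ether among three benzyl ethers. Its precursors are a dibenzylated phloroglucinaldehyde and a TIPS ynol ether made by ester homologation. Fluoride then frees O3 alone for sulfation before hydrogenolysis.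

Key step: step 4

Assumption: the target is drawn as the hydrogen sulfate, so the sulfate ester is carried as its sodium salt and protonated only in the last, cold work-up; the free acid should be kept cold and dry.

Step 1
Reactants: 1 2,4,6-trihydroxybenzaldehyde
Product: 2 2,4-bis(benzyloxy)-6-hydroxybenzaldehyde
Conditions: BnBr (2.05 equiv), K2CO3 (2.2 equiv), DMF, 0 °C to rt
Reagents that add atoms: benzyl bromide, BrCc1ccccc1
Why: Williamson etherification in which the unchelated 4-OH and one ortho OH are alkylated, after which the remaining OH is locked in a hydrogen bond to the formyl oxygen and, with the bromide limited to two equivalents, should stay free.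

Step 2
Reactants: 3 ethyl 4-hydroxybenzoate
Product: 4 ethyl 4-(benzyloxy)benzoate
Conditions: BnBr (1.1 equiv), K2CO3 (1.5 equiv), acetone, reflux
Reagents that add atoms: benzyl bromide, BrCc1ccccc1
Why: Williamson etherification of an acidic para-acyl phenol that offers no competing nucleophilic site.

Step 3
Reactants: 4 ethyl 4-(benzyloxy)benzoate; 5 dibromomethane; 6 triisopropylsilyl chloride
Product: 10 ((4-(benzyloxy)phenyl)ethynyloxy)triisopropylsilane, via dibromomethyllithium 7 (not isolated), via lithium dibromoenolate 8 (not isolated), via lithium ynolate 9 (not isolated)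
Conditions: 5, lithium 2,2,6,6-tetramethylpiperidide, THF, −78 °C; 4; LiN(SiMe3)2, −78 °C; n-BuLi, −78 °C to rt; 6, −78 °C to rt; pentane/aq NaHCO3 work-up, Et3N-deactivated SiO2
Reagents that add atoms: dibromomethane (5), BrCBr; triisopropylsilyl chloride (6), CC(C)[Si](Cl)(C(C)C)C(C)C
Why: Kowalski ester homologation stopped at the ynolate, in which acylation of 7 by the ester and enolisation give 8, bromine–lithium exchange triggers the 1,2-aryl shift of the carbenoid to 9, and a bulky trialkylsilyl chloride silylates the ynolate on oxygen rather than carbon, the butyllithium charge being kept near stoichiometric to spare the benzylic ether position.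

Step 4
Reactants: 2 2,4-bis(benzyloxy)-6-hydroxybenzaldehyde; 10 ((4-(benzyloxy)phenyl)ethynyloxy)triisopropylsilane
Product: 11 5,7-bis(benzyloxy)-2-(4-(benzyloxy)phenyl)-3-((triisopropylsilyl)oxy)-4H-chromen-4-one
Conditions: [Cp*RhCl2]2 (2.5 mol %), anhydrous Cu(OAc)2 (2.2 equiv), anhydrous Na2CO3 (2.5 equiv), 4 Å MS, toluene, 100 °C, N2; 10 (1.5 equiv) added over 3 h
Reagents that add atoms: none
Why: Proposed new method: acetate exchange gives Cp*Rh(OAc)2, the phenoxide of 2 binds trivalent rhodium, acetate-assisted metalation–deprotonation cleaves the formyl C–H bond to a five-membered acyl oxarhodacycle, and coordinated 10 undergoes migratory insertion into the Rh–acyl bond (C4–C3). Ring C, six-membered, closes by C–O reductive elimination (O1–C2) from the resulting seven-membered oxarhodacycle, a formal [4+2] annulation in which the directing oxygen becomes O1, and the monovalent rhodium released is reoxidised by two equivalents of Cu(OAc)2. The closest known reaction type is the rhodium-catalysed oxidative annulation of salicylaldehydes with diaryl, dialkyl and aryl alkyl alkynes to 2,3-disubstituted chromones, which has not been extended to an O-silyl ynol ether. The selectivity needed is regiochemical: oxygen donation makes the aryl-bearing alkyne carbon nucleophilic, so the electrophilic metal should bond there while the migrating acyl group goes to the oxygen-bearing carbon, and this agrees with the habit of aryl alkyl alkynes to place the aryl carbon next to the ring oxygen. No stereocentre is formed. The acid- and silver-sensitive ynol ether is shielded by the bulky TIPS group, a silver-free neutral catalyst, Na2CO3 and sieves that take up AcOH and water, and slow addition, while loss of TIPS after ring closure would only anticipate step 5.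

Step 5
Reactants: 11 5,7-bis(benzyloxy)-2-(4-(benzyloxy)phenyl)-3-((triisopropylsilyl)oxy)-4H-chromen-4-one
Product: 12 5,7-bis(benzyloxy)-2-(4-(benzyloxy)phenyl)-3-hydroxy-4H-chromen-4-one
Conditions: Bu4NF (1.1 equiv), AcOH (1.2 equiv), THF, 0 °C
Reagents that add atoms: none
Why: Fluoride-mediated desilylation driven by Si–F bond formation, in which the enol-type silyl ether is the only fluoride-labile group, the benzyl ethers are inert and the acetic acid buffer keeps the oxygen-sensitive flavonolate from accumulating.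

Step 6
Reactants: 12 5,7-bis(benzyloxy)-2-(4-(benzyloxy)phenyl)-3-hydroxy-4H-chromen-4-one
Product: 14 sodium 5,7-bis(benzyloxy)-2-(4-(benzyloxy)phenyl)-4-oxo-4H-chromen-3-yl sulfate, via pyridinium sulfate salt 13 (not isolated)
Conditions: SO3·pyridine (5 equiv), pyridine, 50 °C; then aq NaHCO3, 0 °C; toluene co-evaporation; SiO2 (CH2Cl2–MeOH)
Reagents that add atoms: sulfur trioxide–pyridine complex, O=S(=O)([O-])[n+]1ccccc1; sodium hydrogen carbonate, [Na+].OC(=O)[O-]
Why: O-sulfation with a sulfur trioxide–amine complex, a standard reaction of partially benzylated flavonols, meets O3 as the only free hydroxyl, and exchange of pyridinium for sodium gives an acid-free salt and removes the amine that would slow the palladium catalyst of step 7.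

Step 7
Reactants: 14 sodium 5,7-bis(benzyloxy)-2-(4-(benzyloxy)phenyl)-4-oxo-4H-chromen-3-yl sulfate
Product: 16 kaempferol 3-O-sulfate, via sodium kaempferol 3-sulfate 15 (not isolated)
Conditions: H2 (1 atm), Pd/C, THF–MeOH–H2O, rt; filter; HCl (1.0 equiv), H2O, 0 °C; C18 desalting, lyophilisation
Reagents that add atoms: none
Why: Catalytic hydrogenolysis of aryl benzyl ethers, which leaves sulfate monoester salts and the tetrasubstituted C2=C3 bond of flavonols untouched, is followed by exchange of sodium for a proton in the cold so that the acid-labile O3–S bond should not be solvolysed.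

Compound list
1 | 2,4,6-trihydroxybenzaldehyde | O=Cc1c(O)cc(O)cc1O | starting material
2 | 2,4-bis(benzyloxy)-6-hydroxybenzaldehyde | O=Cc1c(O)cc(OCc2ccccc2)cc1OCc1ccccc1 | intermediate
3 | ethyl 4-hydroxybenzoate | CCOC(=O)c1ccc(O)cc1 | starting material
4 | ethyl 4-(benzyloxy)benzoate | CCOC(=O)c1ccc(OCc2ccccc2)cc1 | intermediate
5 | dibromomethane | BrCBr | starting material
6 | triisopropylsilyl chloride | CC(C)[Si](Cl)(C(C)C)C(C)C | starting material
7 | dibromomethyllithium | [Li]C(Br)Br | intermediate
8 | lithium 1-(4-(benzyloxy)phenyl)-2,2-dibromoethen-1-olate | [Li]OC(=C(Br)Br)c1ccc(OCc2ccccc2)cc1 | intermediate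
9 | lithium 2-(4-(benzyloxy)phenyl)ethyn-1-olate | [Li]OC#Cc1ccc(OCc2ccccc2)cc1 | intermediate
10 | ((4-(benzyloxy)phenyl)ethynyloxy)triisopropylsilane | CC(C)[Si](OC#Cc1ccc(OCc2ccccc2)cc1)(C(C)C)C(C)C | intermediate
11 | 5,7-bis(benzyloxy)-2-(4-(benzyloxy)phenyl)-3-((triisopropylsilyl)oxy)-4H-chromen-4-one | O=c1c(O[Si](C(C)C)(C(C)C)C(C)C)c(-c2ccc(OCc3ccccc3)cc2)oc2cc(OCc3ccccc3)cc(OCc3ccccc3)c12 | intermediate
12 | 5,7-bis(benzyloxy)-2-(4-(benzyloxy)phenyl)-3-hydroxy-4H-chromen-4-one | O=c1c(O)c(-c2ccc(OCc3ccccc3)cc2)oc2cc(OCc3ccccc3)cc(OCc3ccccc3)c12 | intermediate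
13 | pyridinium 5,7-bis(benzyloxy)-2-(4-(benzyloxy)phenyl)-4-oxo-4H-chromen-3-yl sulfate | O=c1c(OS(=O)(=O)[O-])c(-c2ccc(OCc3ccccc3)cc2)oc2cc(OCc3ccccc3)cc(OCc3ccccc3)c12.c1cc[nH+]cc1 | intermediate
14 | sodium 5,7-bis(benzyloxy)-2-(4-(benzyloxy)phenyl)-4-oxo-4H-chromen-3-yl sulfate | O=c1c(OS(=O)(=O)[O-])c(-c2ccc(OCc3ccccc3)cc2)oc2cc(OCc3ccccc3)cc(OCc3ccccc3)c12.[Na+] | intermediate
15 | sodium 5,7-dihydroxy-2-(4-hydroxyphenyl)-4-oxo-4H-chromen-3-yl sulfate | O=c1c(OS(=O)(=O)[O-])c(-c2ccc(O)cc2)oc2cc(O)cc(O)c12.[Na+] | intermediate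
16 | kaempferol 3-O-sulfate (5,7-dihydroxy-2-(4-hydroxyphenyl)-4-oxo-4H-chromen-3-yl hydrogen sulfate) | O=c1c(OS(=O)(=O)O)c(-c2ccc(O)cc2)oc2cc(O)cc(O)c12 | target

Total step count: 7. Longest linear sequence: 6 (steps 2, 3, 4, 5, 6, 7).

Steps most likely to fail

1. Step 4.
- **What may go wrong:** The ynol ether may be destroyed before insertion by acetate or acid addition, copper-mediated oxidation or thermal oxygen-to-carbon silyl migration. Insertion may take the reversed orientation, or the acyl rhodium species may decarbonylate.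
- **Fallback:** This uses known chemistry, sets out from ester 4 and comes back at flavonol 12. Commercial 2,4,6-trihydroxyacetophenone is dibenzylated (BnBr, K2CO3, DMF) to 1-(2,4-bis(benzyloxy)-6-hydroxyphenyl)ethan-1-one F1. A crossed Claisen condensation of F1 with 4 (NaH, THF, reflux) gives 1-(2,4-bis(benzyloxy)-6-hydroxyphenyl)-3-(4-(benzyloxy)phenyl)propane-1,3-dione F2. Cyclodehydration (NaOAc, AcOH, 100 °C) gives 5,7-bis(benzyloxy)-2-(4-(benzyloxy)phenyl)-4H-chromen-4-one F3. Dimethyldioxirane (acetone–CH2Cl2, 0 °C) epoxidises C2=C3 to the racemic cis-fused 4,6-bis(benzyloxy)-1a-(4-(benzyloxy)phenyl)-1a,7a-dihydro-7H-oxireno[2,3-b]chromen-7-one F4. Catalytic p-TsOH then opens F4 to 12.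

2. Step 3.
- **What may go wrong:** Surplus alkyllithium may deprotonate the benzylic position of the aryl benzyl ether and cause Wittig rearrangement. The carbenoid rearrangement may be incomplete, the alkoxide and amide bases may consume the silyl chloride, and the ynol ether may hydrolyse on silica.
- **Fallback:** This sets out from ester 4 and comes back at ynolate 9. LiAlH4 (THF, 0 °C) gives (4-(benzyloxy)phenyl)methanol F5, and MnO2 (CH2Cl2) gives 4-(benzyloxy)benzaldehyde F6, which can also be bought. Ohira–Bestmann homologation (dimethyl (1-diazo-2-oxopropyl)phosphonate, K2CO3, MeOH) gives 1-(benzyloxy)-4-ethynylbenzene F7. One equivalent of n-BuLi at −78 °C gives lithium (4-(benzyloxy)phenyl)acetylide F8. Oxygenation with lithium tert-butyl peroxide (t-BuOOH, LiN(SiMe3)2, THF, −78 to 0 °C) leads to the same ynolate 9, which is silylated with 6 as in step 3 to give 10. No excess alkyllithium is present at any point.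

3. Step 7.
- **What may go wrong:** The O3–S bond may be solvolysed by acidic residues of the catalyst or during the final protonation. Hydrogenolysis may stall through traces of pyridine or through precipitation of partly debenzylated salts.
- **Fallback:** This sets out from flavonol 12 and comes back at target 16. Compound 12 is treated with 2,2,2-trichloroethyl chlorosulfate (Et3N, DMAP, THF, 0 °C to rt) to give the neutral, chromatographable diester 5,7-bis(benzyloxy)-2-(4-(benzyloxy)phenyl)-4-oxo-4H-chromen-3-yl 2,2,2-trichloroethyl sulfate F9. Transfer hydrogenolysis (Pd/C, HCO2NH4, MeOH–THF, rt) removes the trichloroethyl group and the three benzyl ethers together in a formate-buffered medium. This gives ammonium 5,7-dihydroxy-2-(4-hydroxyphenyl)-4-oxo-4H-chromen-3-yl sulfate F10, which is protonated and desalted as in step 7 to give 16.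

Further compounds
F1 | step 4 | 1-(2,4-bis(benzyloxy)-6-hydroxyphenyl)ethan-1-one | CC(=O)c1c(O)cc(OCc2ccccc2)cc1OCc1ccccc1
F2 | step 4 | 1-(2,4-bis(benzyloxy)-6-hydroxyphenyl)-3-(4-(benzyloxy)phenyl)propane-1,3-dione | O=C(CC(=O)c1ccc(OCc2ccccc2)cc1)c1c(O)cc(OCc2ccccc2)cc1OCc1ccccc1
F3 | step 4 | 5,7-bis(benzyloxy)-2-(4-(benzyloxy)phenyl)-4H-chromen-4-one | O=c1cc(-c2ccc(OCc3ccccc3)cc2)oc2cc(OCc3ccccc3)cc(OCc3ccccc3)c12
F4 | step 4 | 4,6-bis(benzyloxy)-1a-(4-(benzyloxy)phenyl)-1a,7a-dihydro-7H-oxireno[2,3-b]chromen-7-one (racemic, one enantiomer drawn) | O=C1[C@H]2O[C@@]2(c2ccc(OCc3ccccc3)cc2)Oc2cc(OCc3ccccc3)cc(OCc3ccccc3)c12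
F5 | step 3 | (4-(benzyloxy)phenyl)methanol | OCc1ccc(OCc2ccccc2)cc1
F6 | step 3 | 4-(benzyloxy)benzaldehyde | O=Cc1ccc(OCc2ccccc2)cc1
F7 | step 3 | 1-(benzyloxy)-4-ethynylbenzene | C#Cc1ccc(OCc2ccccc2)cc1
F8 | step 3 | lithium (4-(benzyloxy)phenyl)acetylide | [Li]C#Cc1ccc(OCc2ccccc2)cc1
F9 | step 7 | 5,7-bis(benzyloxy)-2-(4-(benzyloxy)phenyl)-4-oxo-4H-chromen-3-yl 2,2,2-trichloroethyl sulfate | O=c1c(OS(=O)(=O)OCC(Cl)(Cl)Cl)c(-c2ccc(OCc3ccccc3)cc2)oc2cc(OCc3ccccc3)cc(OCc3ccccc3)c12
F10 | step 7 | ammonium 5,7-dihydroxy-2-(4-hydroxyphenyl)-4-oxo-4H-chromen-3-yl sulfate | O=c1c(OS(=O)(=O)[O-])c(-c2ccc(O)cc2)oc2cc(O)cc(O)c12.[NH4+]
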